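## Retrosynthetic overview

1. The ten-membered ring and the γ-lactone are closed together in the last step. An ω-formyl allylic bromide carrying a vinyl chloride is cyclised by a divalent-chromium γ-chloroallylation that forms C6–C7, sets C6 (Cl) and C7 (O), creates the C5=C16 methylene and lactonises onto C19.
2. The C7/C8/C17/C19 unit comes from (S)-malate: Fráter–Seebach methylation, then a Seebach dioxolanone aldol onto a ring A C9 aldehyde (C8–C9 bond, C9 stereocentre).
3. Ring A stereocentres: copper-catalysed vinyl addition/aldol on an (R)-4-silyloxy-2-methylcyclohexenone (C10, C1), then LiBH(s-Bu)3 and Narasaka–Prasad reductions (C14, C2); the C11 ketone becomes the spiro-epoxide with LiCH2Cl.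
4. The C2–C6/C16 arm with its (Z)-vinyl chloride comes from carbomagnesiation/chlorination of propargyl alcohol.
5. Ring order: ring A (from a quinone monoketal, CBS reduction) → spiro-epoxide → ten-membered ring and γ-lactone simultaneously.

Assumption: 4-methoxy-3-methylphenol, [2-(1,3-dioxolan-2-yl)ethyl]magnesium bromide (0.5 M in THF), propargyl alcohol, diethyl (S)-malate and all reagents are purchasable; locants C1–C20 in names follow briarane numbering of the target, β is the face of ring A that carries the C1 methyl group and α the opposite face.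

## Route

Step 1
Reactants: 1 4-methoxy-3-methylphenol
Product: 2 4,4-dimethoxy-3-methylcyclohexa-2,5-dien-1-one
Conditions: PhI(OAc)2, MeOH, 0 °C
Reagents that add atoms: methanol (CO)
Why: Oxidative dearomatisation of a para-alkoxyphenol, in which the phenoxenium ion formed with the iodine diacetate is trapped by methanol at the methoxy-bearing carbon to give the quinone monoketal; no stereocentre is formed.

Step 2
Reactants: 2 4,4-dimethoxy-3-methylcyclohexa-2,5-dien-1-one
Product: 3 4,4-dimethoxy-3-methylcyclohex-2-en-1-one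
Conditions: H2 (1 atm), RhCl(PPh3)3 (5 mol %), benzene, rt
Reagents that add atoms: none
Why: Chemoselective homogeneous hydrogenation, in which RhCl(PPh3)3 saturates only the disubstituted C5=C6 alkene and leaves the methyl-bearing trisubstituted enone alkene; no stereocentre.

Step 3
Reactants: 3 4,4-dimethoxy-3-methylcyclohex-2-en-1-one
Product: 4 (R)-4,4-dimethoxy-3-methylcyclohex-2-en-1-ol
Conditions: (S)-1-methyl-3,3-diphenyltetrahydro-1H,3H-pyrrolo[1,2-c][1,3,2]oxazaborole (10 mol %), catecholborane, toluene, −78 °C; then aq. NaOH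
Reagents that add atoms: none
Why: Corey–Bakshi–Shibata reduction, in which the alkenyl side of the enone acts as the large group so the (S)-oxazaborolidine delivers hydride to give the (R)-allylic alcohol (this carbon becomes C11 and later steers the conjugate addition).

Step 4
Reactants: 4 (R)-4,4-dimethoxy-3-methylcyclohex-2-en-1-ol
Product: 6 (R)-4-[(tert-butyldimethylsilyl)oxy]-2-methylcyclohex-2-en-1-one, via silyl ether ketal 5 (not isolated)
Conditions: TBSCl, imidazole, DMF, rt; then 5 % aq. oxalic acid, THF, rt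
Reagents that add atoms: tert-butyldimethylsilyl chloride (CC(C)(C)[Si](C)(C)Cl); water (O)
Why: Silyl ether formation followed by mild hydrolysis of the allylic dimethyl ketal (the TBS ether survives oxalic acid) releases the transposed enone without touching the carbinol stereocentre.

Step 5
Reactants: 7 [2-(1,3-dioxolan-2-yl)ethyl]magnesium bromide (2.2 equiv); 8 prop-2-yn-1-ol
Product: 10 (Z)-3-chloro-2-[2-(1,3-dioxolan-2-yl)ethyl]prop-2-en-1-ol, via chelated alkenylmagnesium alkoxide 9 (not isolated)
Conditions: CuI (10 mol %), THF, −10 °C → rt; then NCS, −30 → 0 °C; H2O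
Reagents that add atoms: N-chlorosuccinimide (ClN1C(=O)CCC1=O)
Why: Hydroxyl-directed copper-catalysed carbomagnesiation of the propargylic alkoxide puts the alkyl group on C2 and magnesium on C3 in a five-membered chelate (anti addition), and NCS chlorinates the alkenyl–Mg bond with retention, so Cl ends cis to CH2OH (Z).

Step 6
Reactants: 10 (Z)-3-chloro-2-[2-(1,3-dioxolan-2-yl)ethyl]prop-2-en-1-ol
Product: 11 2-[(Z)-4-chloro-3-{[(4-methoxybenzyl)oxy]methyl}but-3-en-1-yl]-1,3-dioxolane
Conditions: NaH, 4-methoxybenzyl chloride, tetrabutylammonium iodide (cat.), THF/DMF, 0 °C → rt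
Reagents that add atoms: 4-methoxybenzyl chloride (COc1ccc(CCl)cc1)
Why: Williamson etherification of the sodium alkoxide; the vinyl chloride and the acetal are inert to NaH at this temperature.

Step 7
Reactants: 11 2-[(Z)-4-chloro-3-{[(4-methoxybenzyl)oxy]methyl}but-3-en-1-yl]-1,3-dioxolane
Product: 12 (Z)-4-(chloromethylidene)-5-[(4-methoxybenzyl)oxy]pentanal
Conditions: 1 M aq. HCl, THF, rt
Reagents that add atoms: water (O)
Why: Acid-catalysed acetal hydrolysis; the PMB ether and the vinyl chloride tolerate dilute HCl at rt.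

Step 8
Reactants: 13 diethyl (S)-malate
Product: 15 diethyl (2S,3R)-2-hydroxy-3-methylbutanedioate, via dilithium alkoxide enolate 14 (not isolated)
Conditions: LiN(i-Pr)2 (2.2 equiv), THF, −78 → −20 °C; then MeI, −78 → 0 °C; H2O
Reagents that add atoms: iodomethane (CI)
Why: Fráter–Seebach alkylation, in which the lithium-chelated alkoxide enolate is methylated anti to the alkoxide-bearing carbon to give the anti (2S,3R) diester (about 9:1), fixing the future C17 methyl centre next to C8.

Step 9
Reactants: 15 diethyl (2S,3R)-2-hydroxy-3-methylbutanedioate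
Product: 16 (2S,3R)-2-hydroxy-3-methylbutanedioic acid
Conditions: KOH, H2O/EtOH, rt; then aq. HCl to pH 1
Reagents that add atoms: potassium hydroxide ([K+].[OH-])
Why: Saponification of both esters; the dicarboxylate alkoxide is not enolised by aqueous KOH at rt, so neither stereocentre epimerises.

Step 10
Reactants: 16 (2S,3R)-2-hydroxy-3-methylbutanedioic acid
Product: 17 (2R)-2-[(2S,4S)-2-tert-butyl-5-oxo-1,3-dioxolan-4-yl]propanoic acid
Conditions: t-BuCHO, p-toluenesulfonic acid (cat.), H2SO4 (cat.), pentane, reflux (water separator)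
Reagents that add atoms: pivalaldehyde (CC(C)(C)C=O)
Why: Seebach acetalisation of the α-hydroxy acid unit gives the five-membered dioxolanone in preference to the six-membered dioxanone, and the thermodynamically favoured cis isomer (tert-butyl cis to the side chain, new acetal centre S) is obtained after crystallisation.

Step 11
Reactants: 17 (2R)-2-[(2S,4S)-2-tert-butyl-5-oxo-1,3-dioxolan-4-yl]propanoic acid
Product: 18 methyl (2R)-2-[(2S,4S)-2-tert-butyl-5-oxo-1,3-dioxolan-4-yl]propanoate
Conditions: Me3SiCHN2, MeOH/toluene, 0 °C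
Reagents that add atoms: (trimethylsilyl)diazomethane (C[Si](C)(C)C=[N+]=[N-])
Why: Diazoalkane methylation of the free carboxylic acid is neutral and leaves the base-sensitive dioxolanone untouched.

Step 12
Reactants: 6 (R)-4-[(tert-butyldimethylsilyl)oxy]-2-methylcyclohex-2-en-1-one; 12 (Z)-4-(chloromethylidene)-5-[(4-methoxybenzyl)oxy]pentanal (1.6 equiv)
Product: 20 ring A aldol adduct (C2 carbinol epimers), via bromomagnesium enolate 19 (not isolated)
Conditions: CH2=CHMgBr (1.3 equiv), CuBr·SMe2 (15 mol %), THF, −78 → −40 °C; then 12, −78 °C; H2O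
Reagents that add atoms: vinylmagnesium bromide (C=C[Mg]Br)
Why: Three-component conjugate addition–aldol coupling, in which the vinyl group adds anti to the C11 silyloxy group (sets C10) and the magnesium enolate attacks 12 on the face anti to the new vinyl group (sets quaternary C1 with methyl β); the C2 carbinol mixture is erased in step 13.

Step 13
Reactants: 20 ring A aldol adduct (C2 carbinol epimers)
Product: 21 ring A 2,14-diketone
Conditions: Dess–Martin periodinane, NaHCO3, CH2Cl2, rt
Reagents that add atoms: none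
Why: Dess–Martin oxidation of the neopentylic secondary alcohol gives the non-enolisable 2,2-disubstituted 1,3-diketone under buffered conditions that avoid retro-Claisen cleavage.

Step 14
Reactants: 21 ring A 2,14-diketone
Product: 22 14α-hydroxy C2 ketone
Conditions: LiBH(s-Bu)3 (1.05 equiv), THF, −78 °C; then H2O
Reagents that add atoms: none
Why: Hindered-hydride reduction, in which the cyclohexanone reacts much faster than the acyclic ketone next to the quaternary carbon and is attacked along the equatorial trajectory, giving the axial 14α-alcohol trans to the C1 methyl group.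

Step 15
Reactants: 22 14α-hydroxy C2 ketone
Product: 24 (2R)-2,14α-diol, via diethylboron chelate 23 (not isolated)
Conditions: Et2BOMe, THF/MeOH (4:1), −78 °C; then NaBH4, −78 °C; MeOH, AcOH
Reagents that add atoms: none
Why: Narasaka–Prasad reduction, in which the boron chelate between the C14 hydroxyl and the C2 ketone is reduced by external hydride along the axial trajectory of the half-chair (C13 equatorial, C10 axial on the chelate ring), giving the 1,3-syn diol and hence (2R).

Step 16
Reactants: 24 (2R)-2,14α-diol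
Product: 25 2,14-diacetate
Conditions: Ac2O, Et3N, 4-(dimethylamino)pyridine, CH2Cl2, rt
Reagents that add atoms: acetic anhydride (CC(=O)OC(C)=O)
Why: Nucleophile-catalysed acetylation esterifies both hindered secondary hydroxyls; no other free nucleophile is present.

Step 17
Reactants: 25 2,14-diacetate
Product: 26 11α-alcohol
Conditions: HF·pyridine, pyridine, THF, 0 °C → rt
Reagents that add atoms: none
Why: Buffered fluoride desilylation cleaves the secondary TBS ether while the acetates, the PMB ether and both alkenes are untouched.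

Step 18
Reactants: 26 11α-alcohol
Product: 27 C11 ketone
Conditions: Dess–Martin periodinane, NaHCO3, CH2Cl2, 0 °C → rt
Reagents that add atoms: none
Why: Dess–Martin oxidation under buffered conditions gives the C11 ketone and keeps the now α-positioned C10 centre in its stable equatorial-vinyl configuration.

Step 19
Reactants: 27 C11 ketone
Product: 29 11β,20-spiro-epoxide, via lithium chlorohydrin alkoxide 28 (not isolated)
Conditions: ICH2Cl, MeLi·LiBr, THF, −78 °C → rt
Reagents that add atoms: chloroiodomethane (ClCI)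
Why: Carbenoid addition then intramolecular Williamson closure, in which chloromethyllithium made in situ by iodine–lithium exchange adds to the ketone at −78 °C from the equatorial (α) side because the axial path is blocked by the syn-axial C1 methyl group, and the alkoxide displaces chloride to give the epoxide with oxygen axial (β).

Step 20
Reactants: 29 11β,20-spiro-epoxide
Product: 31 C9 aldehyde, via vicinal diol 30 (not isolated)
Conditions: OsO4 (2 mol %), NaIO4, 2,6-lutidine, dioxane/H2O (3:1), rt
Reagents that add atoms: osmium tetroxide (O=[Os](=O)(=O)=O); sodium periodate ([Na+].[O-]I(=O)(=O)=O)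
Why: Lemieux–Johnson oxidation, in which OsO4 dihydroxylates the monosubstituted terminal alkene far faster than the electron-poor trisubstituted vinyl chloride and NaIO4 cleaves the diol, with 2,6-lutidine buffering the medium for the epoxide.

Step 21
Reactants: 18 methyl (2R)-2-[(2S,4S)-2-tert-butyl-5-oxo-1,3-dioxolan-4-yl]propanoate (1.3 equiv); 31 C9 aldehyde
Product: 34 (8R,9R) aldol acetate, via lithium enolate 32 (not isolated), via lithium aldolate 33 (not isolated)
Conditions: LiN(SiMe3)2 (1.25 equiv), THF, −78 °C; then 31, −78 °C; then Ac2O, −78 → 0 °C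
Reagents that add atoms: acetic anhydride (CC(=O)OC(C)=O)
Why: Seebach self-regeneration-of-stereocentres aldol, in which the dioxolanone enolate reacts on the face anti to the tert-butyl group so C9 replaces H at C8 with retention, the Zimmerman–Traxler chair (C17 cis to the enolate oxygen) and Felkin–Anh attack anti to C1 of the aldehyde both give (9R), and the aldolate is acetylated before it can lactonise.

Step 22
Reactants: 34 (8R,9R) aldol acetate
Product: 35 C7 dimethylamide with free 8-hydroxyl
Conditions: Me2NH (2 M in THF, 5 equiv), 0 °C → rt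
Reagents that add atoms: dimethylamine (CNC)
Why: Aminolysis of the dioxolanone, an activated acylal ester whose expelled hemiacetal loses pivalaldehyde and frees the C8 hydroxyl, while the hindered acetates, the methyl ester and the neopentylic epoxide CH2 react far more slowly.

Step 23
Reactants: 35 C7 dimethylamide with free 8-hydroxyl
Product: 36 C7 aldehyde (PMB ether)
Conditions: Cp2Zr(H)Cl (2.5 equiv), THF, rt, 20 min; then H2O, silica gel
Reagents that add atoms: none
Why: Hydrozirconation of the tertiary amide gives a zirconated hemiaminal that cannot be reduced further and hydrolyses to the aldehyde, esters and the epoxide being left alone; C8 has no hydrogen, so the aldehyde cannot epimerise.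

Step 24
Reactants: 36 C7 aldehyde (PMB ether)
Product: 37 C16 allylic alcohol
Conditions: DDQ (2,3-dichloro-5,6-dicyano-1,4-benzoquinone), CH2Cl2/pH 7 buffer (10:1), 0 °C
Reagents that add atoms: none
Why: Oxidative PMB cleavage, in which DDQ converts the electron-rich benzyl ether into an oxocarbenium ion that is hydrolysed to the primary allylic alcohol; aldehyde, epoxide and vinyl chloride are inert.

Step 25
Reactants: 37 C16 allylic alcohol
Product: 39 C16 allylic bromide, via allylic mesylate 38 (not isolated)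
Conditions: MsCl, Et3N, CH2Cl2, −30 °C; then LiBr, THF, 0 °C
Reagents that add atoms: lithium bromide ([Li+].[Br-])
Why: Selective mesylation of the primary allylic hydroxyl (the tertiary C8 hydroxyl does not react at −30 °C) and SN2 displacement by bromide leave the non-enolisable aldehyde untouched.

Step 26
Reactants: 39 C16 allylic bromide
Product: 42 target CNP0104093.4, via allylchromium dichloride 40 (not isolated), via hydroxy ester 41 (not isolated)
Conditions: CrCl2 (8 equiv), THF (0.003 M, slow addition of 39), 0 °C → rt; then H2O, silica gel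
Reagents that add atoms: none
Why: Proposed new method: divalent chromium inserts into the allylic C16–Br bond to give a γ-chloroallylchromium species that equilibrates by 1,3-metallotropic shift to the isomer with Cl trans to CH2–Cr and adds through its γ-carbon C6 to the C7 aldehyde in a six-membered chair transition state, which closes the ten-membered ring, places Cl on C6 anti to the new C7–O bond, moves the alkene to C5=C16 and, by Felkin–Anh attack (C8–O antiperiplanar), sets C7 so that its alkoxide closes the γ-lactone on the C19 methyl ester; the closest known reactions are the intermolecular Nozaki–Hiyama addition of γ-chloroallylchromium from 1,3-dichloropropene to aldehydes (anti chlorohydrins) and intramolecular Nozaki–Hiyama allylations that close ten-membered carbocycles.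

## Compound list

1 | 4-methoxy-3-methylphenol | COc1ccc(O)cc1C | starting material
2 | 4,4-dimethoxy-3-methylcyclohexa-2,5-dien-1-one | COC1(OC)C=CC(=O)C=C1C | intermediate
3 | 4,4-dimethoxy-3-methylcyclohex-2-en-1-one | COC1(OC)CCC(=O)C=C1C | intermediate
4 | (R)-4,4-dimethoxy-3-methylcyclohex-2-en-1-ol | COC1(OC)CC[C@@H](O)C=C1C | intermediate
5 | (R)-tert-butyl[(4,4-dimethoxy-3-methylcyclohex-2-en-1-yl)oxy]dimethylsilane | COC1(OC)CC[C@@H](O[Si](C)(C)C(C)(C)C)C=C1C | intermediate (not isolated)
6 | (R)-4-[(tert-butyldimethylsilyl)oxy]-2-methylcyclohex-2-en-1-one | CC1=C[C@H](O[Si](C)(C)C(C)(C)C)CCC1=O | intermediate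
7 | [2-(1,3-dioxolan-2-yl)ethyl]magnesium bromide | Br[Mg]CCC1OCCO1 | starting material
8 | prop-2-yn-1-ol | C#CCO | starting material
9 | bromomagnesium (Z)-3-(bromomagnesio)-2-[2-(1,3-dioxolan-2-yl)ethyl]prop-2-en-1-olate | Br[Mg]/C=C(/CCC1OCCO1)\CO[Mg]Br | intermediate (not isolated)
10 | (Z)-3-chloro-2-[2-(1,3-dioxolan-2-yl)ethyl]prop-2-en-1-ol | Cl/C=C(/CCC1OCCO1)\CO | intermediate
11 | 2-[(Z)-4-chloro-3-{[(4-methoxybenzyl)oxy]methyl}but-3-en-1-yl]-1,3-dioxolane | Cl/C=C(/CCC1OCCO1)\COCc2ccc(OC)cc2 | intermediate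
12 | (Z)-4-(chloromethylidene)-5-[(4-methoxybenzyl)oxy]pentanal | Cl/C=C(/CCC=O)\COCc1ccc(OC)cc1 | intermediate
13 | diethyl (S)-malate | CCOC(=O)C[C@H](O)C(=O)OCC | starting material
14 | dilithium alkoxide ester enolate of 13 | CCOC(O[Li])=C[C@H](O[Li])C(=O)OCC | intermediate (not isolated)
15 | diethyl (2S,3R)-2-hydroxy-3-methylbutanedioate | CCOC(=O)[C@H](C)[C@H](O)C(=O)OCC | intermediate
16 | (2S,3R)-2-hydroxy-3-methylbutanedioic acid | OC(=O)[C@H](C)[C@H](O)C(=O)O | intermediate
17 | (2R)-2-[(2S,4S)-2-tert-butyl-5-oxo-1,3-dioxolan-4-yl]propanoic acid | OC(=O)[C@H](C)[C@@H]1O[C@H](C(C)(C)C)OC1=O | intermediate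
18 | methyl (2R)-2-[(2S,4S)-2-tert-butyl-5-oxo-1,3-dioxolan-4-yl]propanoate | COC(=O)[C@H](C)[C@@H]1O[C@H](C(C)(C)C)OC1=O | intermediate
19 | ring A bromomagnesium enolate (C14 O–MgBr, C1=C14; 10β-vinyl trans to 11α-OTBS) | CC1=C(O[Mg]Br)CC[C@@H](O[Si](C)(C)C(C)(C)C)[C@@H]1C=C | intermediate (not isolated)
20 | ring A aldol adduct: C14 ketone, 1β-methyl, 1α-chain C2H(OH)–C3H2–C4H2–C5(=C6HCl, Z)–C16H2OPMB (both C2 epimers), 10β-vinyl, 11α-OTBS | Cl/C=C(/CCC(O)[C@@]1(C)C(=O)CC[C@@H](O[Si](C)(C)C(C)(C)C)[C@@H]1C=C)\COCc2ccc(OC)cc2 | intermediate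
21 | ring A 2,14-diketone (as 20 with C2=O) | Cl/C=C(/CCC(=O)[C@@]1(C)C(=O)CC[C@@H](O[Si](C)(C)C(C)(C)C)[C@@H]1C=C)\COCc2ccc(OC)cc2 | intermediate
22 | 14α-hydroxy C2 ketone (axial OH trans to the C1 methyl) | Cl/C=C(/CCC(=O)[C@@]1(C)[C@@H](O)CC[C@@H](O[Si](C)(C)C(C)(C)C)[C@@H]1C=C)\COCc2ccc(OC)cc2 | intermediate
23 | diethylboron chelate (14-O-diethylborinate) of 22 | Cl/C=C(/CCC(=O)[C@@]1(C)[C@@H](OB(CC)CC)CC[C@@H](O[Si](C)(C)C(C)(C)C)[C@@H]1C=C)\COCc2ccc(OC)cc2 | intermediate (not isolated)
24 | (2R)-2,14α-diol (1,3-syn), 10β-vinyl, 11α-OTBS | Cl/C=C(/CC[C@@H](O)[C@@]1(C)[C@@H](O)CC[C@@H](O[Si](C)(C)C(C)(C)C)[C@@H]1C=C)\COCc2ccc(OC)cc2 | intermediate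
25 | 2,14-diacetate of 24 | Cl/C=C(/CC[C@@H](OC(C)=O)[C@@]1(C)[C@@H](OC(C)=O)CC[C@@H](O[Si](C)(C)C(C)(C)C)[C@@H]1C=C)\COCc2ccc(OC)cc2 | intermediate
26 | 11α-alcohol (2,14-diacetate, 10β-vinyl) | Cl/C=C(/CC[C@@H](OC(C)=O)[C@@]1(C)[C@@H](OC(C)=O)CC[C@@H](O)[C@@H]1C=C)\COCc2ccc(OC)cc2 | intermediate
27 | C11 ketone (2,14-diacetate, 10β-vinyl) | Cl/C=C(/CC[C@@H](OC(C)=O)[C@@]1(C)[C@@H](OC(C)=O)CCC(=O)[C@@H]1C=C)\COCc2ccc(OC)cc2 | intermediate
28 | lithium alkoxide of the C11 chloromethyl carbinol (O β, CH2Cl α) | Cl/C=C(/CC[C@@H](OC(C)=O)[C@@]1(C)[C@@H](OC(C)=O)CC[C@@](O[Li])(CCl)[C@@H]1C=C)\COCc2ccc(OC)cc2 | intermediate (not isolated)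
29 | 11β,20-spiro-epoxide (oxirane O β, CH2 α; 2,14-diacetate, 10β-vinyl) | Cl/C=C(/CC[C@@H](OC(C)=O)[C@@]1(C)[C@@H](OC(C)=O)CC[C@@]3(CO3)[C@@H]1C=C)\COCc2ccc(OC)cc2 | intermediate
30 | vicinal diol from the C10 vinyl group of 29 (carbinol epimers) | Cl/C=C(/CC[C@@H](OC(C)=O)[C@@]1(C)[C@@H](OC(C)=O)CC[C@@]3(CO3)[C@@H]1C(O)CO)\COCc2ccc(OC)cc2 | intermediate (not isolated)
31 | C9 aldehyde (10β-formyl spiro-epoxide diacetate) | Cl/C=C(/CC[C@@H](OC(C)=O)[C@@]1(C)[C@@H](OC(C)=O)CC[C@@]3(CO3)[C@@H]1C=O)\COCc2ccc(OC)cc2 | intermediate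
32 | lithium enolate of 18 | COC(=O)[C@H](C)C1=C(O[Li])O[C@@H](C(C)(C)C)O1 | intermediate (not isolated)
33 | lithium aldolate (C9 O–Li; C8 spiro-dioxolanone) | Cl/C=C(/CC[C@@H](OC(C)=O)[C@@]1(C)[C@@H](OC(C)=O)CC[C@@]3(CO3)[C@@H]1[C@@H](O[Li])[C@]4(O[C@H](C(C)(C)C)OC4=O)[C@@H](C)C(=O)OC)\COCc2ccc(OC)cc2 | intermediate (not isolated)
34 | (8R,9R) aldol acetate: 2,9,14-triacetate, C8 in the 2-tert-butyl-dioxolanone (C7 carbonyl), (17R)-methyl, C19 methyl ester | Cl/C=C(/CC[C@@H](OC(C)=O)[C@@]1(C)[C@@H](OC(C)=O)CC[C@@]3(CO3)[C@@H]1[C@@H](OC(C)=O)[C@]4(O[C@H](C(C)(C)C)OC4=O)[C@@H](C)C(=O)OC)\COCc2ccc(OC)cc2 | intermediate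
35 | C7 N,N-dimethylamide with free (8R)-hydroxyl | Cl/C=C(/CC[C@@H](OC(C)=O)[C@@]1(C)[C@@H](OC(C)=O)CC[C@@]3(CO3)[C@@H]1[C@@H](OC(C)=O)[C@@](O)(C(=O)N(C)C)[C@@H](C)C(=O)OC)\COCc2ccc(OC)cc2 | intermediate
36 | C7 aldehyde with free (8R)-hydroxyl (C16 PMB ether) | Cl/C=C(/CC[C@@H](OC(C)=O)[C@@]1(C)[C@@H](OC(C)=O)CC[C@@]3(CO3)[C@@H]1[C@@H](OC(C)=O)[C@@](O)(C=O)[C@@H](C)C(=O)OC)\COCc2ccc(OC)cc2 | intermediate
37 | C16 allylic alcohol (C7 aldehyde) | Cl/C=C(/CC[C@@H](OC(C)=O)[C@@]1(C)[C@@H](OC(C)=O)CC[C@@]3(CO3)[C@@H]1[C@@H](OC(C)=O)[C@@](O)(C=O)[C@@H](C)C(=O)OC)\CO | intermediate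
38 | C16 allylic mesylate | Cl/C=C(/CC[C@@H](OC(C)=O)[C@@]1(C)[C@@H](OC(C)=O)CC[C@@]3(CO3)[C@@H]1[C@@H](OC(C)=O)[C@@](O)(C=O)[C@@H](C)C(=O)OC)\COS(C)(=O)=O | intermediate (not isolated)
39 | C16 allylic bromide (C7 aldehyde, (Z)-vinyl chloride) | Cl/C=C(/CC[C@@H](OC(C)=O)[C@@]1(C)[C@@H](OC(C)=O)CC[C@@]3(CO3)[C@@H]1[C@@H](OC(C)=O)[C@@](O)(C=O)[C@@H](C)C(=O)OC)\CBr | intermediate
40 | C16 allylchromium dichloride (γ-chloroallyl, equilibrating alkene geometry) | ClC=C(CC[C@@H](OC(C)=O)[C@@]1(C)[C@@H](OC(C)=O)CC[C@@]3(CO3)[C@@H]1[C@@H](OC(C)=O)[C@@](O)(C=O)[C@@H](C)C(=O)OC)C[Cr](Cl)Cl | intermediate (not isolated)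
41 | macrocyclic hydroxy ester (seco-lactone of 42: 7-OH, C19 methyl ester, 6-Cl, C5=C16) | C=C1CC[C@@H](OC(C)=O)[C@@]2(C)[C@@H](OC(C)=O)CC[C@@]3(CO3)[C@@H]2[C@@H](OC(C)=O)[C@](O)([C@@H](C)C(=O)OC)[C@@H](O)[C@H]1Cl | intermediate (not isolated)
42 | CNP0104093.4: 2,9,14-triacetoxy-6-chloro-8-hydroxy-11,20-epoxybriar-5(16)-en-18,7-olide, (1S,2R,6S,7R,8R,9R,10S,11S,14S,17R) | C=C1CC[C@@H](OC(C)=O)[C@@]2(C)[C@@H](OC(C)=O)CC[C@@]3(CO3)[C@@H]2[C@@H](OC(C)=O)[C@]2(O)[C@@H](C)C(=O)O[C@H]2[C@H]1Cl | target

## Step count and risks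

Total step count: 26. Longest linear sequence: 19 steps (steps 1–4, then 12–26); fragment C (steps 5–7) enters at step 12 and fragment B (steps 8–11) at step 21.

The three steps most likely to fail:

Step 26 (macrocyclising γ-chloroallylation). The risks are oligomerisation, chelation by the free C8 hydroxyl overriding Felkin–Anh control at C7, and opening of the epoxide by Lewis-acidic trivalent chromium. The fallback sets out from 37 and comes back to the route at 41. The primary allylic hydroxyl of 37 is acylated with methyl chloroformate and pyridine to give allylic methyl carbonate F1. Pd(PPh3)4 (5 mol %) with InI (2 equiv) in THF then ionises the carbonate to a π-allylpalladium species that is reductively transmetallated to an allylindium reagent. This adds through its γ-carbon to the C7 aldehyde under high dilution to give hydroxy ester 41, which lactonises to 42 as in step 26. This swaps one-electron insertion into a bromide for π-allyl umpolung, avoids the labile bromide 39 and the chromium salts, and runs under nearly neutral conditions.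

Step 21 (Seebach aldol on a hindered, enolisable aldehyde). The risks are competing deprotonation at C17 of the ester side chain, retro-aldol, and lactonisation of the aldolate. The fallback sets out from 17 and 31 and comes back at 34. The free acid 17 is doubly deprotonated with LiN(SiMe3)2 (2.1 equiv) to its carboxylate–enolate dianion, in which the side chain can no longer be enolised. Addition of 31 and an Ac2O quench give, after aqueous work-up, the aldol acetate carboxylic acid F2. Me3SiCHN2 in MeOH/toluene esterifies F2 to 34.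

Step 22 (aminolysis at the carbonyl next to the quaternary C8). The risks are slow opening and competing attack on acetates. The fallback sets out from 34 and comes back at 36. EtSLi in THF at −78 °C opens the dioxolanone to the S-ethyl thioester F3 (free 8-hydroxyl, pivalaldehyde lost). Et3SiH with palladium on carbon (Pd/C) in acetone (Fukuyama reduction) then converts F3 directly into aldehyde 36, so steps 22 and 23 are replaced by an acyl-transfer/hydrosilane pair that never uses an amine or a zirconium hydride.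

## Further compounds

F1 | step 26 | C16 allylic methyl carbonate of 37 | Cl/C=C(/CC[C@@H](OC(C)=O)[C@@]1(C)[C@@H](OC(C)=O)CC[C@@]3(CO3)[C@@H]1[C@@H](OC(C)=O)[C@@](O)(C=O)[C@@H](C)C(=O)OC)\COC(=O)OC
F2 | step 21 | C19 carboxylic acid analogue of 34 | Cl/C=C(/CC[C@@H](OC(C)=O)[C@@]1(C)[C@@H](OC(C)=O)CC[C@@]3(CO3)[C@@H]1[C@@H](OC(C)=O)[C@]4(O[C@H](C(C)(C)C)OC4=O)[C@@H](C)C(=O)O)\COCc2ccc(OC)cc2
F3 | step 22 | C7 S-ethyl thioester with free 8-hydroxyl | Cl/C=C(/CC[C@@H](OC(C)=O)[C@@]1(C)[C@@H](OC(C)=O)CC[C@@]3(CO3)[C@@H]1[C@@H](OC(C)=O)[C@@](O)(C(=O)SCC)[C@@H](C)C(=O)OC)\COCc2ccc(OC)cc2
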